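**Retrosynthetic overview**
1. Target 17 ⇐ 16 (acetylation of C13–OH) ⇐ 13 (α‑methylenation of the lactone).
2. 13 ⇐ acyclic dialdehyde ester 11: one reductive C13–C14 (pinacol) coupling whose C14 alkoxide lactonizes at once; the 14‑membered carbocycle and the γ‑lactone close together and C13/C14 are set.
3. 11 ⇐ thioester 8 (terminal allylic oxidation; thioester → aldehyde) ⇐ Evans alkylation of succinyl imide 5 with epoxyfarnesyl triflate 6 (sets C1).
4. 6 ⇐ Sharpless epoxidation of farnesol (sets C3 and C4).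
5. Ring order: oxirane (step 1), then carbocycle and γ‑lactone together (step 8).

Assumption: metal enolates and alkoxides are treated as the numbered compound they derive from and are not numbered separately; cembrane numbering is used (ring C1–C14; C15, C16, C17 = lactone α‑carbon, carbonyl, exocyclic CH2; farnesol C1, C2, C3, C12 become C2, C3, C4, C13).

**Route**

Step 1
Reactants: 1 (2E,6E)-farnesol
Product: 2 (2S,3S)-2,3-epoxyfarnesol
Conditions: Ti(OiPr)4 (5 mol %), L-(+)-diethyl tartrate (6 mol %), tBuOOH, 4 Å MS, CH2Cl2, −20 °C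
Reagents that add atoms: tert-butyl hydroperoxide, CC(C)(C)OO
Why: Sharpless–Katsuki asymmetric epoxidation, in which the titanium tartrate complex epoxidizes only the allylic-alcohol alkene and L-(+)-tartrate delivers oxygen to the face that gives the (2S,3S)-epoxide (C3 and C4 of the target), as with geraniol.

Step 2
Reactants: 3 (S)-4-benzyl-1,3-oxazolidin-2-one; 4 methyl 4-chloro-4-oxobutanoate
Product: 5 methyl 4-[(4S)-4-benzyl-2-oxo-1,3-oxazolidin-3-yl]-4-oxobutanoate
Conditions: n-BuLi, THF, −78 °C; then 4, −78 → 0 °C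
Reagents that add atoms: none
Why: N-acylation of the lithiated Evans oxazolidinone by the acid chloride, with no new stereocenter.

Step 3
Reactants: 2 (2S,3S)-2,3-epoxyfarnesol; 5 succinyl imide
Product: 7 methyl (3S)-3-{[(4S)-4-benzyl-2-oxo-1,3-oxazolidin-3-yl]carbonyl}-4-{(2S,3S)-3-[(3E)-4,8-dimethylnona-3,7-dien-1-yl]-3-methyloxiran-2-yl}butanoate, via epoxyfarnesyl triflate 6 (not isolated)
Conditions: 2: Tf2O, 2,6-lutidine, CH2Cl2, −78 °C; 5: NaN(SiMe3)2, THF, −78 °C; then 6 added, −78 → −30 °C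
Reagents that add atoms: none
Why: Evans asymmetric alkylation, in which the chelated Z sodium enolate of 5 displaces the primary triflate (SN2) on the face opposite the benzyl group and so sets C1 as S, while the trisubstituted epoxide is not attacked at low temperature.

Step 4
Reactants: 7 alkylated imide
Product: 8 methyl (3S)-3-[(ethylsulfanyl)carbonyl]-4-{(2S,3S)-3-[(3E)-4,8-dimethylnona-3,7-dien-1-yl]-3-methyloxiran-2-yl}butanoate
Conditions: EtSH, n-BuLi, THF, 0 °C
Reagents that add atoms: ethanethiol, CCS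
Why: Transthioesterification of the N-acyloxazolidinone by lithium ethanethiolate at the exocyclic carbonyl gives the thioester without epimerizing C1 and releases the auxiliary.

Step 5
Reactants: 8 thioester
Product: 9 methyl (3S)-3-[(ethylsulfanyl)carbonyl]-4-{(2S,3S)-3-[(3E,7E)-9-hydroxy-4,8-dimethylnona-3,7-dien-1-yl]-3-methyloxiran-2-yl}butanoate
Conditions: SeO2 (0.5 equiv), tBuOOH, salicylic acid (cat.), CH2Cl2, 25 °C
Reagents that add atoms: tert-butyl hydroperoxide, CC(C)(C)OO
Why: Sharpless SeO2/tBuOOH allylic oxidation (ene reaction then [2,3]-sigmatropic shift) hydroxylates the (E)-methyl of the most accessible, terminal trisubstituted alkene and gives the (E)-allylic alcohol (future C13).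

Step 6
Reactants: 9 hydroxy thioester
Product: 10 methyl (3S)-3-formyl-4-{(2S,3S)-3-[(3E,7E)-9-hydroxy-4,8-dimethylnona-3,7-dien-1-yl]-3-methyloxiran-2-yl}butanoate
Conditions: Et3SiH, Pd/C (5 mol % Pd), CH2Cl2, 25 °C
Reagents that add atoms: none
Why: Fukuyama reduction, in which palladium-catalyzed hydrosilane reduction of the thioester stops at the aldehyde (C14) and leaves ester, epoxide, allylic alcohol and trisubstituted alkenes intact.

Step 7
Reactants: 10 hydroxy aldehyde
Product: 11 methyl (3S)-3-formyl-4-{(2S,3S)-3-[(3E,7E)-4,8-dimethyl-9-oxonona-3,7-dien-1-yl]-3-methyloxiran-2-yl}butanoate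
Conditions: MnO2 (20 equiv), CH2Cl2, 25 °C
Reagents that add atoms: none
Why: MnO2 oxidizes only the allylic alcohol, under neutral conditions that give the (E)-enal (C13) without epimerizing the α-stereocenter of the C14 aldehyde.

Step 8
Reactants: 11 dialdehyde ester
Product: 13 (1S,3S,4S,13S,14S,7E,11E)-3,4-epoxy-13-hydroxy-17-norcembra-7,11-dien-16,14-olide, via seco diol ester 12 (not isolated)
Conditions: [V2Cl3(THF)6]2[Zn2Cl6] (2.5 equiv V), CH2Cl2, 25 °C, 11 added over 10 h (final 2 mM); NaKC4H4O6 (aq); then imidazole (cat.), CH2Cl2, 25 °C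
Reagents that add atoms: none
Why: Proposed new method: an intramolecular version of the vanadium-mediated cross-pinacol coupling (closest known reaction type: intermolecular divalent-vanadium coupling of a 3-formylpropanoate- or 3-formylpropanamide-type chelating aldehyde with a second aldehyde to threo diols, and low-valent-metal pinacol closures of 14-membered carbocycles), in which the metal binds the C14 aldehyde and the C16 ester carbonyl in a seven-membered chelate, the vanadium-bound ketyl adds 1,2 to the enal carbonyl on the chelate face anti to the C2 chain (C13 trans to C2 across the future lactone) through the threo-selective dinuclear transition state (13S,14S), and the C14 alkoxide then closes the γ-lactone with loss of methanol, so that carbocycle and lactone form in one operation.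

Step 9
Reactants: 13 hydroxy lactone
Product: 16 (1S,3S,4S,13S,14S,7E,11E)-3,4-epoxy-13-hydroxycembra-7,11,15(17)-trien-16,14-olide, via Mannich base 14 (not isolated), via trimethylammonium iodide 15 (not isolated)
Conditions: LiN(iPr)2 (2.2 equiv), THF, −78 °C; CH2=NMe2+ I−, −78 → 0 °C; MeI, MeOH, 25 °C; NaHCO3 (aq), CH2Cl2, 25 °C
Reagents that add atoms: N,N-dimethylmethyleneiminium iodide (Eschenmoser's salt), C=[N+](C)C.[I-]
Why: Eschenmoser α-methylenation, in which the alkoxide/lactone-enolate dianion undergoes a Mannich reaction at C15 and N-methylation followed by base-induced β-elimination of trimethylamine gives the exocyclic alkene, no existing stereocenter being touched.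

Step 10
Reactants: 16 13-hydroxy α-methylene lactone
Product: 17 (1S,3S,4S,13S,14S,7E,11E)-13-acetoxy-3,4-epoxycembra-7,11,15(17)-trien-16,14-olide
Conditions: Ac2O, pyridine, 4-(dimethylamino)pyridine (cat.), CH2Cl2, 0 → 25 °C
Reagents that add atoms: acetic anhydride, CC(=O)OC(C)=O
Why: Nucleophile-catalyzed O-acylation of the secondary allylic alcohol at C13 with retention of configuration.

**Compound list**

1 | (2E,6E)-farnesol | OC/C=C(\C)CC/C=C(\C)CCC=C(C)C | starting material
2 | (2S,3S)-2,3-epoxyfarnesol | OC[C@@H]1O[C@@]1(C)CC/C=C(\C)CCC=C(C)C | intermediate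
3 | (S)-4-benzyl-1,3-oxazolidin-2-one | O=C1N[C@@H](Cc2ccccc2)CO1 | starting material
4 | methyl 4-chloro-4-oxobutanoate | COC(=O)CCC(Cl)=O | starting material
5 | methyl 4-[(4S)-4-benzyl-2-oxo-1,3-oxazolidin-3-yl]-4-oxobutanoate | COC(=O)CCC(=O)N1C(=O)OC[C@@H]1Cc1ccccc1 | intermediate
6 | (2S,3S)-2,3-epoxyfarnesyl trifluoromethanesulfonate | FC(F)(F)S(=O)(=O)OC[C@@H]1O[C@@]1(C)CC/C=C(\C)CCC=C(C)C | intermediate (not isolated)
7 | alkylated imide: methyl (3S)-3-{[(4S)-4-benzyl-2-oxo-1,3-oxazolidin-3-yl]carbonyl}-4-{(2S,3S)-3-[(3E)-4,8-dimethylnona-3,7-dien-1-yl]-3-methyloxiran-2-yl}butanoate | COC(=O)C[C@H](C[C@@H]1O[C@@]1(C)CC/C=C(\C)CCC=C(C)C)C(=O)N1C(=O)OC[C@@H]1Cc1ccccc1 | intermediate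
8 | S-ethyl thioester: methyl (3S)-3-[(ethylsulfanyl)carbonyl]-4-{(2S,3S)-3-[(3E)-4,8-dimethylnona-3,7-dien-1-yl]-3-methyloxiran-2-yl}butanoate | COC(=O)C[C@H](C[C@@H]1O[C@@]1(C)CC/C=C(\C)CCC=C(C)C)C(=O)SCC | intermediate
9 | hydroxy thioester: as 8 with terminal (E)-CH2OH (C13) | COC(=O)C[C@H](C[C@@H]1O[C@@]1(C)CC/C=C(\C)CC/C=C(\C)CO)C(=O)SCC | intermediate
10 | hydroxy aldehyde: methyl (3S)-3-formyl-4-{(2S,3S)-3-[(3E,7E)-9-hydroxy-4,8-dimethylnona-3,7-dien-1-yl]-3-methyloxiran-2-yl}butanoate | COC(=O)C[C@H](C[C@@H]1O[C@@]1(C)CC/C=C(\C)CC/C=C(\C)CO)C=O | intermediate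
11 | dialdehyde ester: methyl (3S)-3-formyl-4-{(2S,3S)-3-[(3E,7E)-4,8-dimethyl-9-oxonona-3,7-dien-1-yl]-3-methyloxiran-2-yl}butanoate | COC(=O)C[C@H](C[C@@H]1O[C@@]1(C)CC/C=C(\C)CC/C=C(\C)C=O)C=O | intermediate
12 | seco diol ester: methyl 2-[(1S,3S,4S,13S,14S,7E,11E)-3,4-epoxy-13,14-dihydroxy-4,8,12-trimethylcyclotetradeca-7,11-dien-1-yl]acetate (cembrane ring numbering) | COC(=O)C[C@@H]1C[C@@H]2O[C@@]2(C)CC/C=C(\C)CC/C=C(\C)[C@H](O)[C@H]1O | intermediate (not isolated)
13 | (1S,3S,4S,13S,14S,7E,11E)-3,4-epoxy-13-hydroxy-17-norcembra-7,11-dien-16,14-olide (trans-fused γ-lactone, C15 = CH2) | O=C1O[C@H]2[C@H](C1)C[C@@H]1O[C@@]1(C)CC/C=C(\C)CC/C=C(\C)[C@@H]2O | intermediate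
14 | Mannich base: 13 carrying CH2NMe2 on C15 (C15 epimers) | CN(C)CC1C(=O)O[C@H]2[C@H]1C[C@@H]1O[C@@]1(C)CC/C=C(\C)CC/C=C(\C)[C@@H]2O | intermediate (not isolated)
15 | trimethylammonium iodide of 14 | C[N+](C)(C)CC1C(=O)O[C@H]2[C@H]1C[C@@H]1O[C@@]1(C)CC/C=C(\C)CC/C=C(\C)[C@@H]2O.[I-] | intermediate (not isolated)
16 | (1S,3S,4S,13S,14S,7E,11E)-3,4-epoxy-13-hydroxycembra-7,11,15(17)-trien-16,14-olide | C=C1C(=O)O[C@H]2[C@H]1C[C@@H]1O[C@@]1(C)CC/C=C(\C)CC/C=C(\C)[C@@H]2O | intermediate
17 | (1S,3S,4S,13S,14S,7E,11E)-13-acetoxy-3,4-epoxycembra-7,11,15(17)-trien-16,14-olide | C=C1C(=O)O[C@H]2[C@H]1C[C@@H]1O[C@@]1(C)CC/C=C(\C)CC/C=C(\C)[C@@H]2OC(C)=O | target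

**Step count**
Total: 10 steps. Longest linear sequence: 9 steps (1, then 3 to 10) from farnesol.

**Three steps most likely to fail, each with a fallback**

Step 8 (vanadium pinacol closure with lactonization). Risks are oligomerization, coupling at C11 of the enal ketyl instead of at the carbonyl, opening of the epoxide by the Lewis-acidic vanadium and zinc chlorides, and erythro or cis-fused diastereomers. The fallback replaces reductive coupling by carbene umpolung and sets C13 afterwards. Setting out from 11, 3-benzyl-5-(2-hydroxyethyl)-4-methylthiazolium chloride and Et3N at high dilution effect an intramolecular crossed acyloin condensation to the macrocyclic ketol ester methyl 2-[(1S,3S,4S,7E,11E)-3,4-epoxy-14-hydroxy-4,8,12-trimethyl-13-oxocyclotetradeca-7,11-dien-1-yl]acetate F1. A catalytic amount of DBU lactonizes it and equilibrates C14 (α to the ketone) to the trans-fused (1S,3S,4S,14S,7E,11E)-3,4-epoxy-13-oxo-17-norcembra-7,11-dien-16,14-olide F2. Luche reduction (NaBH4, CeCl3·7H2O, MeOH, −78 °C) then adds hydride anti to the C14–O bond (Felkin–Anh) and gives the 13S alcohol, which is compound 13.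

Step 3 (enolate alkylation by an epoxy triflate). Risks are decomposition of the triflate, elimination, and sluggish SN2 next to the oxirane. The fallback builds the C1–C2 bond by olefination and sets C1 by hydrogenation. Setting out from 2, SO3·pyridine/DMSO/Et3N gives (2R,3S)-2,3-epoxyfarnesal F3. Horner–Wadsworth–Emmons reaction with the dilithium salt of 2-(diethoxyphosphoryl)-4-methoxy-4-oxobutanoic acid gives (2E)-2-(2-methoxy-2-oxoethyl)-3-{(2S,3S)-3-[(3E)-4,8-dimethylnona-3,7-dien-1-yl]-3-methyloxiran-2-yl}prop-2-enoic acid F4. Asymmetric hydrogenation of this itaconate-type acid with [Rh(cod)(Et-DuPhos)]BF4 (ligand enantiomer chosen for 2S; H2, MeOH) reduces only the chelating acrylic acid alkene and gives (2S)-2-({(2S,3S)-3-[(3E)-4,8-dimethylnona-3,7-dien-1-yl]-3-methyloxiran-2-yl}methyl)-4-methoxy-4-oxobutanoic acid F5. Thioesterification (EtSH, dicyclohexylcarbodiimide, 4-(dimethylamino)pyridine) returns to the route at compound 8.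

Step 9 (methylenation through the dianion). Risks are incomplete Mannich reaction, amine re-addition to the new acceptor, and iodide opening of the epoxide during quaternization. The fallback uses an aldol/E1cB sequence that also installs the acetate. Setting out from 13, LiN(iPr)2 (2.2 equiv) and gaseous formaldehyde give the 15-(hydroxymethyl) lactone F6. Ac2O/pyridine acetylates both hydroxyls to the 13-acetoxy-15-(acetoxymethyl) lactone F7. DBU in CH2Cl2 then eliminates acetic acid from the β-acetoxy lactone (E1cB) and gives compound 17 directly.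

**Further compounds**
F1 | step 8 | methyl 2-[(1S,3S,4S,7E,11E)-3,4-epoxy-14-hydroxy-4,8,12-trimethyl-13-oxocyclotetradeca-7,11-dien-1-yl]acetate (C14 epimers) | COC(=O)C[C@@H]1C[C@@H]2O[C@@]2(C)CC/C=C(\C)CC/C=C(\C)C(=O)C1O
F2 | step 8 | (1S,3S,4S,14S,7E,11E)-3,4-epoxy-13-oxo-17-norcembra-7,11-dien-16,14-olide | O=C1O[C@H]2[C@H](C1)C[C@@H]1O[C@@]1(C)CC/C=C(\C)CC/C=C(\C)C2=O
F3 | step 3 | (2R,3S)-2,3-epoxyfarnesal | O=C[C@@H]1O[C@@]1(C)CC/C=C(\C)CCC=C(C)C
F4 | step 3 | (2E)-2-(2-methoxy-2-oxoethyl)-3-{(2S,3S)-3-[(3E)-4,8-dimethylnona-3,7-dien-1-yl]-3-methyloxiran-2-yl}prop-2-enoic acid | OC(=O)/C(CC(=O)OC)=C/[C@@H]1O[C@@]1(C)CC/C=C(\C)CCC=C(C)C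
F5 | step 3 | (2S)-2-({(2S,3S)-3-[(3E)-4,8-dimethylnona-3,7-dien-1-yl]-3-methyloxiran-2-yl}methyl)-4-methoxy-4-oxobutanoic acid | OC(=O)[C@H](CC(=O)OC)C[C@@H]1O[C@@]1(C)CC/C=C(\C)CCC=C(C)C
F6 | step 9 | 15-(hydroxymethyl) derivative of 13 (C15 epimers) | OCC1C(=O)O[C@H]2[C@H]1C[C@@H]1O[C@@]1(C)CC/C=C(\C)CC/C=C(\C)[C@@H]2O
F7 | step 9 | 13-acetoxy-15-(acetoxymethyl) lactone (C15 epimers) | CC(=O)OCC1C(=O)O[C@H]2[C@H]1C[C@@H]1O[C@@]1(C)CC/C=C(\C)CC/C=C(\C)[C@@H]2OC(C)=O
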